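The octalin (C2 = alkylidene carbon, C4a=C8a = ring-fusion alkene, C5 = gem-dimethyl carbon) is cut at C4-C4a, back to the enol triflate of a 6-alkyl-2,2-dimethylcyclohexanone. The key step makes this ring from a cyclopentanone: 2-diazopropane places C5 with both methyl groups into the C4a(=O)-C6 bond, which in one operation enlarges the ring, sets the quaternary carbon and leaves a ketone that can enolise only towards C8a. It exploits that C5 lies between alkene carbon C4a and methylene C6 of the dimethylcyclohexene ring. The precursor is a 2-alkylcyclopentanone whose side chain already fixes the alkene geometry as a vinyl iodide; the dioxane is joined by Suzuki coupling.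

Key step: step 4

Remark: octalin atoms are labelled C1-C8a as above. The atoms of the acid part are labelled D1 (carboxyl carbon) to D9 (vinylic CH), with D3 and D6 the dioxane carbons. Compounds 7 and 10 are racemic at C8a, which becomes sp2 in step 5.

Step 1
Reactants: 1 prop-2-yn-1-ol
Product: 3 (Z)-2-(iodomethylidene)but-3-en-1-ol (iodine cis to CH2OH), via vinylmagnesium chelate 2 (not isolated)
Conditions: CH2=CHMgBr (2.5 equiv), CuI (10 mol%), THF, -10 °C to rt; then I2, THF, -40 °C
Reagents that add atoms: vinylmagnesium bromide C=C[Mg]Br; iodine II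
Why: Copper-catalysed anti-carbomagnesiation of a propargylic alkoxide puts the vinyl group (C3, C4) on the inner alkyne carbon and magnesium on the outer one inside a five-membered chelate, so iodinolysis with retention fixes iodine on D9 cis to the CH2OH carbon (C1), which is the geometry of the final exocyclic alkene.

Step 2
Reactants: 3 (Z)-2-(iodomethylidene)but-3-en-1-ol
Product: 4 (Z)-2-(bromomethyl)-1-iodobuta-1,3-diene (iodine cis to CH2Br)
Conditions: CBr4, PPh3, CH2Cl2, 0 °C
Reagents that add atoms: carbon tetrabromide BrC(Br)(Br)Br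
Why: Appel reaction, in which bromide displaces the activated primary allylic alcohol by SN2 under neutral conditions, so the iododiene and its geometry are not touched.

Step 3
Reactants: 5 cyclopentanone; 4 (Z)-2-(bromomethyl)-1-iodobuta-1,3-diene
Product: 7 rac-2-[(2E)-2-(iodomethylidene)but-3-en-1-yl]cyclopentan-1-one (iodine cis to the ring-bound CH2), via lithium enolate 6 (not isolated)
Conditions: LDA, THF, -78 °C; then 4, -78 to -20 °C
Reagents that add atoms: none
Why: Kinetic enolate alkylation (SN2) with a reactive primary allylic bromide forms C8a-C1 without allylic transposition and keeps the vinyl iodide geometry, and the new stereocentre C8a needs no control because step 5 makes it sp2.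

Step 4
Reactants: 7 rac-2-[(2E)-2-(iodomethylidene)but-3-en-1-yl]cyclopentan-1-one; 8 acetone hydrazone
Product: 10 rac-6-[(2E)-2-(iodomethylidene)but-3-en-1-yl]-2,2-dimethylcyclohexan-1-one, via 2-diazopropane 9 (not isolated)
Conditions: 8, yellow HgO, KOH (cat.), Et2O, -15 °C, cold ethereal 9 distilled over; then 7, Sc(OTf)3 (10 mol%), CH2Cl2/Et2O, -78 to -40 °C
Reagents that add atoms: none
Why: Sc(III) activates the ketone, the nucleophilic carbon of 9 adds to C4a, and the diazonium alkoxide collapses by a 1,2-shift of the ring bond antiperiplanar to N2, which leaves as dinitrogen while the carbonyl group re-forms. The closest known reaction type is the Lewis acid catalysed Buchner-Curtius-Schlotterbeck homologation of cycloalkanones with disubstituted diazoalkanes. No ring is closed by cyclisation: the five-membered ring C4a-C8a-C8-C7-C6 takes up C5 and becomes six-membered through the alkyl shift. No stereocentre is created, since C5 carries two methyl groups and C8a stays racemic until step 5. The step needs migration of methylene C6 and not of the substituted C8a, which the known preference of this reaction for the less substituted alkyl group and the bulk of the CMe2-N2 unit next to the side chain should secure. It also needs a single insertion and no dipolar cycloaddition to the iododiene: the product ketone is flanked by a quaternary and a tertiary carbon and should not react again, and at low temperature the electron-rich dipole should prefer the activated carbonyl group.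

Step 5
Reactants: 10 rac-6-[(2E)-2-(iodomethylidene)but-3-en-1-yl]-2,2-dimethylcyclohexan-1-one
Product: 12 2-[(2E)-2-(iodomethylidene)but-3-en-1-yl]-6,6-dimethylcyclohex-1-en-1-yl trifluoromethanesulfonate, via potassium enolate 11 (not isolated)
Conditions: KHMDS, THF, -78 °C; then PhNTf2, -78 °C to rt
Reagents that add atoms: N-phenylbis(trifluoromethanesulfonimide) O=S(=O)(N(c1ccccc1)S(=O)(=O)C(F)(F)F)C(F)(F)F
Why: Enolate O-sulfonylation, in which the quaternary C5 allows deprotonation only at C8a, so the enol triflate fixes the tetrasubstituted C4a=C8a double bond regiospecifically and without acid.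

Step 6
Reactants: 13 6-methylhept-5-en-2-one
Product: 14 (S)-2-methyl-2-(4-methylpent-3-en-1-yl)oxirane
Conditions: Me3S(O)Cl, NaH, THF (ylide solution); La-Li3-tris(binaphthoxide) (5 mol%, BINOL antipode that gives the S epoxide), (2,4,6-(MeO)3C6H2)3P=O (5 mol%), MS 5A, THF, rt
Reagents that add atoms: trimethylsulfoxonium chloride C[S+](C)(C)=O.[Cl-]
Why: Catalytic asymmetric Corey-Chaykovsky epoxidation of a methyl ketone, in which the chiral La-Li-BINOL complex binds ketone and ylide and tells methyl from the alkyl chain, sets D6 as the S epoxide that step 12 will invert.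

Step 7
Reactants: 14 (S)-2-methyl-2-(4-methylpent-3-en-1-yl)oxirane
Product: 16 3-[(2S)-2-methyloxiran-2-yl]propanal, via secondary ozonide 15 (not isolated)
Conditions: O3, CH2Cl2, -78 °C; then Me2S, -78 °C to rt
Reagents that add atoms: ozone [O-][O+]=O
Why: Ozonolysis with reductive work-up cleaves the only C=C bond to the aldehyde that becomes D3, and the epoxide and its stereocentre are inert to ozone and dimethyl sulfide.

Step 8
Reactants: 16 3-[(2S)-2-methyloxiran-2-yl]propanal
Product: 18 (3R,4S)-3-methyl-6-[(2S)-2-methyloxiran-2-yl]hex-1-en-4-ol, via pinacol borate ester 17 (not isolated)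
Conditions: (E)-crotyl-Bpin, (R)-TRIP (5 mol%, the antipode that gives the 4S carbinol), MS 4A, toluene, -30 °C; neutral aqueous work-up
Reagents that add atoms: (E)-crotylboronic acid pinacol ester C/C=C/CB1OC(C)(C)C(C)(C)O1
Why: Chiral phosphoric acid catalysed crotylboration through a closed chair transition state, in which the E crotyl geometry gives the anti D2-methyl/D3-hydroxyl relation and the catalyst selects the aldehyde face, sets D2 in its final configuration and D3 opposite to the final one, ready for inversion in step 13.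

Step 9
Reactants: 18 (3R,4S)-3-methyl-6-[(2S)-2-methyloxiran-2-yl]hex-1-en-4-ol
Product: 19 (3R,4S)-3-methyl-6-[(2S)-2-methyloxiran-2-yl]hex-1-en-4-yl methanesulfonate
Conditions: MsCl, Et3N, CH2Cl2, -20 °C
Reagents that add atoms: methanesulfonyl chloride CS(=O)(=O)Cl
Why: Sulfonate ester formation at oxygen keeps the D3 configuration, turns D3 into the electrophile for step 13 and removes the free hydroxyl group before it can open the epoxide to a tetrahydrofuran.

Step 10
Reactants: 19 (3R,4S)-3-methyl-6-[(2S)-2-methyloxiran-2-yl]hex-1-en-4-yl methanesulfonate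
Product: 21 (2R,3S)-1-hydroxy-2-methyl-5-[(2S)-2-methyloxiran-2-yl]pentan-3-yl methanesulfonate, via secondary ozonide 20 (not isolated)
Conditions: O3, CH2Cl2, -78 °C; then NaBH4, MeOH, -78 to 0 °C
Reagents that add atoms: ozone [O-][O+]=O
Why: Ozonolysis with borohydride work-up takes the vinyl group down to the D1 hydroxymethyl group, and the immediate reduction at low temperature should outrun beta-elimination of the mesylate, so D2 and D3 stay intact.

Step 11
Reactants: 21 (2R,3S)-1-hydroxy-2-methyl-5-[(2S)-2-methyloxiran-2-yl]pentan-3-yl methanesulfonate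
Product: 22 (2R,3S)-1-[(tert-butyldiphenylsilyl)oxy]-2-methyl-5-[(2S)-2-methyloxiran-2-yl]pentan-3-yl methanesulfonate
Conditions: TBDPSCl, imidazole, CH2Cl2, 0 °C to rt
Reagents that add atoms: tert-butylchlorodiphenylsilane CC(C)(C)[Si](Cl)(c1ccccc1)c1ccccc1
Why: Silyl ether protection keeps D1 at the alcohol level, where no E1cB loss of the D3 leaving group is possible, and the tert-butyldiphenylsilyl group should stand the acidic step 12.

Step 12
Reactants: 22 (2R,3S)-1-[(tert-butyldiphenylsilyl)oxy]-2-methyl-5-[(2S)-2-methyloxiran-2-yl]pentan-3-yl methanesulfonate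
Product: 23 (2R,3S,6R)-1-[(tert-butyldiphenylsilyl)oxy]-6-hydroperoxy-7-hydroxy-2,6-dimethylheptan-3-yl methanesulfonate
Conditions: H2O2 (anhydrous, ethereal, excess), phosphomolybdic acid (5 mol%), Et2O, rt
Reagents that add atoms: hydrogen peroxide OO
Why: Acid-catalysed perhydrolysis of a 2,2-disubstituted epoxide, in which hydrogen peroxide attacks the tertiary carbon D6 from the side opposite to the C-O bond in a borderline SN2 opening, should turn the S epoxide into the 6R hydroperoxide with the final arrangement at D6.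

Step 13
Reactants: 23 (2R,3S,6R)-1-[(tert-butyldiphenylsilyl)oxy]-6-hydroperoxy-7-hydroxy-2,6-dimethylheptan-3-yl methanesulfonate
Product: 24 [(3R,6R)-6-{(2R)-1-[(tert-butyldiphenylsilyl)oxy]propan-2-yl}-3-methyl-1,2-dioxan-3-yl]methanol
Conditions: Cs2CO3, DMF, 0 °C to rt
Reagents that add atoms: none
Why: Intramolecular Williamson-type alkylation of the hydroperoxide anion (6-exo-tet SN2) closes the 1,2-dioxane with inversion at D3, which turns the anti D2/D3 pair into the required syn pair and places the D6 methyl group cis to the D3 side chain.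

Step 14
Reactants: 24 [(3R,6R)-6-{(2R)-1-[(tert-butyldiphenylsilyl)oxy]propan-2-yl}-3-methyl-1,2-dioxan-3-yl]methanol
Product: 25 (3R,6R)-6-{(2R)-1-[(tert-butyldiphenylsilyl)oxy]propan-2-yl}-3-methyl-1,2-dioxane-3-carbaldehyde
Conditions: Dess-Martin periodinane, NaHCO3, CH2Cl2, 0 °C
Reagents that add atoms: none
Why: Dess-Martin oxidation under buffered, metal-free conditions gives the aldehyde (D7) without touching the O-O bond, and the alpha carbon D6 is quaternary and cannot epimerise.

Step 15
Reactants: 25 (3R,6R)-6-{(2R)-1-[(tert-butyldiphenylsilyl)oxy]propan-2-yl}-3-methyl-1,2-dioxane-3-carbaldehyde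
Product: 26 tert-butyl{(2R)-2-[(3R,6R)-6-ethenyl-6-methyl-1,2-dioxan-3-yl]propoxy}diphenylsilane
Conditions: Ph3PCH3Br, KHMDS, THF, -78 to 0 °C
Reagents that add atoms: methyltriphenylphosphonium bromide C[P+](c1ccccc1)(c1ccccc1)c1ccccc1.[Br-]
Why: Wittig methylenation of the non-enolisable aldehyde adds D8 and gives the terminal vinyl group needed for hydroboration, a transformation that dialkyl peroxides are known to survive.

Step 16
Reactants: 26 tert-butyl{(2R)-2-[(3R,6R)-6-ethenyl-6-methyl-1,2-dioxan-3-yl]propoxy}diphenylsilane; 12 2-[(2E)-2-(iodomethylidene)but-3-en-1-yl]-6,6-dimethylcyclohex-1-en-1-yl trifluoromethanesulfonate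
Product: 28 dienyl triflate in which D8 has replaced iodine (chain cis to C1 and trans to the vinyl group; enol triflate intact), via B-alkyl-9-BBN 27 (not isolated)
Conditions: 9-BBN-H (1.0 equiv), THF, rt; then aq. Cs2CO3, 12, PdCl2(dppf) (5 mol%), AsPh3, DMF, rt
Reagents that add atoms: none
Why: B-alkyl Suzuki-Miyaura coupling, in which 9-BBN adds to the terminal carbon of the vinyl group and palladium inserts into the vinyl iodide much faster than into the crowded tetrasubstituted enol triflate, forms D8-D9 with retention so that the chain ends up cis to C1.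

Step 17
Reactants: 28 dienyl triflate
Product: 30 tert-butyl{(2R)-2-[(3R,6S)-6-{(3Z)-3-[5,5-dimethyl-3,4,5,6,7,8-hexahydronaphthalen-2(1H)-ylidene]propyl}-6-methyl-1,2-dioxan-3-yl]propoxy}diphenylsilane, via B-alkyl-9-BBN 29 (not isolated)
Conditions: 9-BBN-H (1.1 equiv), THF, 0 °C to rt; then PdCl2(dppf) (10 mol%), AsPh3, aq. Cs2CO3, DMF/THF (high dilution), 45 °C
Reagents that add atoms: none
Why: Intramolecular B-alkyl Suzuki-Miyaura coupling, in which 9-BBN hydroborates only the monosubstituted end of the diene and the alkylborane meets the enol triflate in a six-membered ring closure, forms C4-C4a under basic conditions, so the skipped diene never sees acid and neither double bond moves.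

Step 18
Reactants: 30 silyl ether of the complete skeleton
Product: 31 (2R)-2-[(3R,6S)-6-{(3Z)-3-[5,5-dimethyl-3,4,5,6,7,8-hexahydronaphthalen-2(1H)-ylidene]propyl}-6-methyl-1,2-dioxan-3-yl]propan-1-ol
Conditions: TBAF, AcOH (1:1), THF, rt
Reagents that add atoms: none
Why: Fluoride-induced silyl ether cleavage, buffered with acetic acid to avoid base-induced fragmentation of the peroxide at D3-H, frees the primary alcohol without touching any stereocentre.

Step 19
Reactants: 31 primary alcohol
Product: 33 (2S)-2-[(3R,6S)-6-{(3Z)-3-[5,5-dimethyl-3,4,5,6,7,8-hexahydronaphthalen-2(1H)-ylidene]propyl}-6-methyl-1,2-dioxan-3-yl]propanoic acid (CNP0223199.1), via aldehyde 32 (not isolated)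
Conditions: TEMPO (20 mol%), PhI(OAc)2 (2.2 equiv), MeCN/pH 7 buffer, rt
Reagents that add atoms: water O
Why: Oxoammonium (TEMPO) oxidation with a hypervalent iodine co-oxidant takes the primary alcohol through the aldehyde hydrate to the acid under near-neutral conditions that should spare the alkenes, the peroxide and the D2 stereocentre.

Compound list
1 | prop-2-yn-1-ol | C#CCO | starting material
2 | vinylmagnesium chelate (4-ethenyl-2-magnesa-1-oxacyclopent-3-ene) | C=CC1=C[Mg]OC1 | intermediate
3 | (Z)-2-(iodomethylidene)but-3-en-1-ol | OC/C(C=C)=C\I | intermediate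
4 | (Z)-2-(bromomethyl)-1-iodobuta-1,3-diene | BrC/C(C=C)=C\I | intermediate
5 | cyclopentanone | O=C1CCCC1 | starting material
6 | lithium cyclopent-1-en-1-olate | [Li+].[O-]C1=CCCC1 | intermediate
7 | rac-2-[(2E)-2-(iodomethylidene)but-3-en-1-yl]cyclopentan-1-one | O=C1CCCC1C/C(C=C)=C\I | intermediate
8 | acetone hydrazone | CC(C)=NN | starting material
9 | 2-diazopropane | CC(C)=[N+]=[N-] | intermediate
10 | rac-6-[(2E)-2-(iodomethylidene)but-3-en-1-yl]-2,2-dimethylcyclohexan-1-one | CC1(C)CCCC(C/C(C=C)=C\I)C1=O | intermediate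
11 | potassium enolate of 10 | CC1(C)CCCC(C/C(C=C)=C\I)=C1[O-].[K+] | intermediate
12 | 2-[(2E)-2-(iodomethylidene)but-3-en-1-yl]-6,6-dimethylcyclohex-1-en-1-yl trifluoromethanesulfonate | CC1(C)CCCC(C/C(C=C)=C\I)=C1OS(=O)(=O)C(F)(F)F | intermediate
13 | 6-methylhept-5-en-2-one | CC(=O)CCC=C(C)C | starting material
14 | (S)-2-methyl-2-(4-methylpent-3-en-1-yl)oxirane | CC(C)=CCC[C@@]1(C)CO1 | intermediate
15 | secondary ozonide of 14 | CC1(C)OOC(CC[C@@]2(C)CO2)O1 | intermediate
16 | 3-[(2S)-2-methyloxiran-2-yl]propanal | O=CCC[C@@]1(C)CO1 | intermediate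
17 | pinacol borate ester of 18 | C[C@H](C=C)[C@@H](OB1OC(C)(C)C(C)(C)O1)CC[C@@]2(C)CO2 | intermediate
18 | (3R,4S)-3-methyl-6-[(2S)-2-methyloxiran-2-yl]hex-1-en-4-ol | C[C@H](C=C)[C@@H](O)CC[C@@]1(C)CO1 | intermediate
19 | (3R,4S)-3-methyl-6-[(2S)-2-methyloxiran-2-yl]hex-1-en-4-yl methanesulfonate | C[C@H](C=C)[C@@H](OS(C)(=O)=O)CC[C@@]1(C)CO1 | intermediate
20 | secondary ozonide of 19 | C[C@H](C1OCOO1)[C@@H](OS(C)(=O)=O)CC[C@@]2(C)CO2 | intermediate
21 | (2R,3S)-1-hydroxy-2-methyl-5-[(2S)-2-methyloxiran-2-yl]pentan-3-yl methanesulfonate | C[C@H](CO)[C@@H](OS(C)(=O)=O)CC[C@@]1(C)CO1 | intermediate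
22 | (2R,3S)-1-[(tert-butyldiphenylsilyl)oxy]-2-methyl-5-[(2S)-2-methyloxiran-2-yl]pentan-3-yl methanesulfonate | C[C@H](CO[Si](c1ccccc1)(c1ccccc1)C(C)(C)C)[C@@H](OS(C)(=O)=O)CC[C@@]1(C)CO1 | intermediate
23 | (2R,3S,6R)-1-[(tert-butyldiphenylsilyl)oxy]-6-hydroperoxy-7-hydroxy-2,6-dimethylheptan-3-yl methanesulfonate | C[C@H](CO[Si](c1ccccc1)(c1ccccc1)C(C)(C)C)[C@@H](OS(C)(=O)=O)CC[C@](C)(CO)OO | intermediate
24 | [(3R,6R)-6-{(2R)-1-[(tert-butyldiphenylsilyl)oxy]propan-2-yl}-3-methyl-1,2-dioxan-3-yl]methanol | C[C@H](CO[Si](c1ccccc1)(c1ccccc1)C(C)(C)C)[C@H]1CC[C@](C)(CO)OO1 | intermediate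
25 | (3R,6R)-6-{(2R)-1-[(tert-butyldiphenylsilyl)oxy]propan-2-yl}-3-methyl-1,2-dioxane-3-carbaldehyde | C[C@H](CO[Si](c1ccccc1)(c1ccccc1)C(C)(C)C)[C@H]1CC[C@](C)(C=O)OO1 | intermediate
26 | tert-butyl{(2R)-2-[(3R,6R)-6-ethenyl-6-methyl-1,2-dioxan-3-yl]propoxy}diphenylsilane | C[C@H](CO[Si](c1ccccc1)(c1ccccc1)C(C)(C)C)[C@H]1CC[C@](C)(C=C)OO1 | intermediate
27 | B-alkyl-9-BBN from 26 (boron on D8) | C[C@H](CO[Si](c1ccccc1)(c1ccccc1)C(C)(C)C)[C@H]1CC[C@](C)(CCB2C3CCCC2CCC3)OO1 | intermediate
28 | dienyl triflate (D8-D9 joined; chain cis to C1, trans to the vinyl group) | C[C@H](CO[Si](c1ccccc1)(c1ccccc1)C(C)(C)C)[C@H]1CC[C@](C)(CC/C=C(/C=C)CC2=C(OS(=O)(=O)C(F)(F)F)C(C)(C)CCC2)OO1 | intermediate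
29 | B-alkyl-9-BBN from 28 (boron on C4) | C[C@H](CO[Si](c1ccccc1)(c1ccccc1)C(C)(C)C)[C@H]1CC[C@](C)(CC/C=C(/CCB2C3CCCC2CCC3)CC4=C(OS(=O)(=O)C(F)(F)F)C(C)(C)CCC4)OO1 | intermediate
30 | tert-butyldiphenylsilyl ether of 31 | C[C@H](CO[Si](c1ccccc1)(c1ccccc1)C(C)(C)C)[C@H]1CC[C@](C)(CC/C=C2/CCC3=C(CCCC3(C)C)C2)OO1 | intermediate
31 | (2R)-2-[(3R,6S)-6-{(3Z)-3-[5,5-dimethyl-3,4,5,6,7,8-hexahydronaphthalen-2(1H)-ylidene]propyl}-6-methyl-1,2-dioxan-3-yl]propan-1-ol | C[C@H](CO)[C@H]1CC[C@](C)(CC/C=C2/CCC3=C(CCCC3(C)C)C2)OO1 | intermediate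
32 | (2S)-aldehyde corresponding to 31 | C[C@H](C=O)[C@H]1CC[C@](C)(CC/C=C2/CCC3=C(CCCC3(C)C)C2)OO1 | intermediate
33 | (2S)-2-[(3R,6S)-6-{(3Z)-3-[5,5-dimethyl-3,4,5,6,7,8-hexahydronaphthalen-2(1H)-ylidene]propyl}-6-methyl-1,2-dioxan-3-yl]propanoic acid | C[C@H](C(=O)O)[C@H]1CC[C@](C)(CC/C=C2/CCC3=C(CCCC3(C)C)C2)OO1 | target

Total step count: 19. Longest linear sequence: 14 steps (steps 6 to 19).

Steps most likely to fail

Step 4. Addition of the hindered diazoalkane to the alpha-branched ketone may be so slow that decay of the diazoalkane and its cycloaddition to the iododiene take over. Part of the material may also rearrange by migration of C8a instead of C6.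
Fallback: the insertion is moved ahead of the fragment union.
- Cyclopentanone 5 is treated with 9 (made from 8 as in step 4) and Sc(OTf)3. Both alpha carbons are equal and no diene is present, and the product is 2,2-dimethylcyclohexan-1-one F1.
- LDA can deprotonate F1 only at C8a, giving lithium 6,6-dimethylcyclohex-1-en-1-olate F2.
- Alkylation of F2 with bromide 4 comes back to the route at 10.

Step 12. The epoxide may ionise to an open tertiary cation, so that the configuration at D6 is partly lost. Peroxide may also attack the CH2 terminus, or the acidic catalyst may strip the silyl ether.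
Fallback: the order of the two C-O bond formations is reversed, setting out from 22.
- The caesium salt of 2-methoxypropan-2-yl hydroperoxide (CsOH, DMF) displaces the mesylate by intermolecular SN2 with inversion at D3. This gives tert-butyl{(2R,3R)-3-[(2-methoxypropan-2-yl)peroxy]-2-methyl-5-[(2S)-2-methyloxiran-2-yl]pentoxy}diphenylsilane F3.
- Mild acid (PPTS in wet CH2Cl2, then camphorsulfonic acid) frees (2R,3R)-1-[(tert-butyldiphenylsilyl)oxy]-2-methyl-5-[(2S)-2-methyloxiran-2-yl]pentan-3-yl hydroperoxide F4.
- F4 opens the epoxide by an intramolecular 6-exo attack at the tertiary carbon with inversion and comes back to the route at 24.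

Step 17. Oxidative addition at the crowded triflate may be slow, so that beta-hydride elimination of the alkylpalladium species and reduction of the O-O bond by palladium(0) or borane compete during prolonged warming.
Fallback: ring A is closed by metathesis, setting out from 28.
- Stille coupling with tributyl(vinyl)stannane (Pd2(dba)3, AsPh3, LiCl, NMP) replaces the triflate by a vinyl group, which has no beta hydrogen on palladium. The product is the 2-ethenyl-3,3-dimethylcyclohexenyl tetraene F5.
- Ring-closing metathesis of the two monosubstituted vinyl groups with a second-generation ruthenium catalyst gives the conjugated C3=C4 triene F6.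
- Diimide (2-nitrobenzenesulfonohydrazide, Et3N) should saturate only the cis-disubstituted C3=C4 bond and come back to the route at 30.

Further compounds
F1 | step 4 | 2,2-dimethylcyclohexan-1-one | CC1(C)CCCCC1=O
F2 | step 4 | lithium 6,6-dimethylcyclohex-1-en-1-olate | CC1(C)CCCC=C1[O-].[Li+]
F3 | step 12 | tert-butyl{(2R,3R)-3-[(2-methoxypropan-2-yl)peroxy]-2-methyl-5-[(2S)-2-methyloxiran-2-yl]pentoxy}diphenylsilane | C[C@H](CO[Si](c1ccccc1)(c1ccccc1)C(C)(C)C)[C@H](OOC(C)(C)OC)CC[C@@]1(C)CO1
F4 | step 12 | (2R,3R)-1-[(tert-butyldiphenylsilyl)oxy]-2-methyl-5-[(2S)-2-methyloxiran-2-yl]pentan-3-yl hydroperoxide | C[C@H](CO[Si](c1ccccc1)(c1ccccc1)C(C)(C)C)[C@H](OO)CC[C@@]1(C)CO1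
F5 | step 17 | 2-ethenyl-3,3-dimethylcyclohexenyl tetraene (vinyl in place of the triflate of 28) | C[C@H](CO[Si](c1ccccc1)(c1ccccc1)C(C)(C)C)[C@H]1CC[C@](C)(CC/C=C(/C=C)CC2=C(C=C)C(C)(C)CCC2)OO1
F6 | step 17 | conjugated C3=C4 triene (3,4-didehydro derivative of 30) | C[C@H](CO[Si](c1ccccc1)(c1ccccc1)C(C)(C)C)[C@H]1CC[C@](C)(CC/C=C2/C=CC3=C(CCCC3(C)C)C2)OO1
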